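Readings and results are simulated with constants of no real substance; the scatter is artificial.

3 questions are asked of 6 flasks, and we take them with one quantity.

| flask | substrate | reagent | capture agent | remark | time |
|---|---|---|---|---|---|
| dawn | 49 mM | 18 mM | 0.98 mM | run made earlier |  |
| midnight | 49 mM | 380 mM | 0.98 mM | run made earlier |  |
| spring | 64 mM | 98 mM | 0.98 mM | run made earlier |  |
| west | 49 mM | 50.0 mM | 0.600 mM |  | 2.5 min |
| south-west | 49 mM | 200 mM | 4.00 mM |  | 2.5 min |
| north | 200 mM | 25.0 mM | 0.980 mM |  | 2.5 min |
| north-east | 12 mM | 400 mM | 0.980 mM |  | 2.5 min |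
| north-west | 49 mM | 98.0 mM | 0.980 mM |  | 2.5 min |
| south | 15 mM | 300 mM | 0.500 mM |  | 2.5 min |

- dawn (time / s: bis adduct / %, substrate / %): 15.0: 1.1, 98.5; 30.0: 1.2, 99.6; 50.0: 0.3, 96.7; 60.0: 0, 96.7; 80.0: 0, 95.7
- midnight (time / s: bis adduct / %, substrate / %): 15.0: 4.1, 77.1; 30.0: 10.0, 61.8; 50.0: 21.8, 44.9; 60.0: 26.1, 40.2; 80.0: 35.9, 28.5
- spring (time / s: bis adduct / %, substrate / %): 10.0: 0, 96.8; 20.0: 0.7, 90.5; 40.0: 1.9, 83.0; 50.0: 0.3, 82.3; 80.0: 4.0, 70.7

(readings scatter by 1 percentage point)

1. the flasks by amount of bis adduct, in percent of the substrate charged, highest first, at 2.5 min (west / south-west / north / north-east / north-west / south)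
2. the amount of bis adduct, in percent of the substrate charged of the flask you put first, at 2.5 min
3. the amount of bis adduct, in percent of the substrate charged of the flask you put last, at 2.5 min

- no earlier run changes the charge of capture agent; that part of a forecast is a guess

The midnight run holds reagent at 380 mM against 49 mM of substrate, so we treat its substrate decay as pseudo-first-order. Its last reading gives, with the scatter of a reading:

k = ln(charged substrate / substrate left) / (c(reagent)·t) = 0.0413 L mol⁻¹ s⁻¹

For north-east, θ = k·c(reagent)·t = 2.48. This is the reagent dose, the number of substrate lifetimes a flask receives. Two additions per substrate would use 6.00% of the north-east reagent charge, so we hold reagent constant there. Bis adduct needs two additions, and we give the second the same k: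

substrate left = exp(−θ)
bis adduct = 1 − (1 + θ)·exp(−θ)

Midnight at its last reading has a dose of 1.26, which gives 35.9% of bis adduct; the reading is 35.9%.

No run changes the capture agent, so we bracket north-east between two extreme flasks:

capture agent idle: 70.8%
capture agent instantly diverts substrate one-for-one up to its charge, 8.17% of the substrate charged: 62.6%

We expect the real flask between these two, so we commit to their midpoint, 66.7%. With k and time held, dose follows reagent charge, so we rank the flasks by reagent. North has the lowest charge and a dose of 0.155. At so small a dose the bis adduct formula comes near θ·θ/2, which gives 1.20%, before any allowance for reagent used up.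

The forecast gives north-east > south > south-west > north-west > west > north, with top 65% (56% to 73%) and low 0.35% (0.1% to 0.7%), noting that “Bis adduct appears with a lag”. Its order is ours, its top is lower than ours, and its low is lower than ours.

    reagent + tris adduct → tetra adduct + by-product (k = 0.0170 L mol⁻¹ s⁻¹)
    substrate + reagent → first product + by-product (k = 0.0440 L mol⁻¹ s⁻¹)
    reagent + bis adduct → tris adduct + by-product (k = 0.00370 L mol⁻¹ s⁻¹)
    bis adduct ⇌ isomer of the product (K = 1.10, k = 0.00370 s⁻¹)
    first product + capture agent → trapped intermediate (k = 1.10 L mol⁻¹ s⁻¹)
    reagent + first product → bis adduct + by-product (k = 0.0590 L mol⁻¹ s⁻¹)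

North-east gives 54.5% of bis adduct, less than the lower extreme, while isomer of the product stands at 15.3% of the substrate charged at 2.50 min. North comes last at 0.406%, and the order is north-east > south > south-west > north-west > west > north. For north-east the dose of 2.48 reckons 8.37% of the substrate charged as left, and that flask holds 7.77%. For south the dose is 1.86, which reckons 15.6% as left, and that flask holds 15.1%.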